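**Retrosynthetic overview**
1. Ring B is opened at its C9=C10 bromoalkene. The target is made in the last step by ring-closing metathesis of the unprotected, fully halogenated monocyclic triene 18, which turns a cyclohexane with two arms into the spiro[5.5]undecane.
2. Enabling feature: the two contiguous fully substituted ring-B carbons, spiro C6 and gem-dimethyl C11, press the C7–C8–C9 arm and the C10 bromovinyl arm together. C11 also shields the bromoalkene, and the C7=C14 methylene could only form three- or four-membered rings and therefore stays out.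
3. The C7–C9 arm grows from a formyl group on C6 by one-carbon Wittig homologation, α-methylenation and a ligand-controlled vinylzinc addition that sets C8.
4. The trans C2–Br/C3–Cl pair is relayed from C6. Bromolactonisation of the C6 acid gives a temporary 2-oxabicyclo[2.2.2]octanone ring, which is reduced and then reopened by a retentive O-to-Cl exchange.
5. Ring A and C6 come from an enantioselective Diels–Alder reaction of isoprene with acrolein 7. Compound 7 comes from prenal through a Claisen rearrangement that creates C11 and the C10 bromoalkene. Ring order: A, temporary lactone, B.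

Key step: step 13

Numbering in the text (chamigrane): ring A = C1–C6 (C2 bears Br, C3 bears Cl and CH3), C6 = spiro carbon, ring B = C6–C11 (C7 bears the exocyclic CH2 = C14, C8 the OH, C10 the vinylic Br, C11 the two CH3).
Assumption: the catalyst antipode in step 5 is assigned from the accepted formyl C–H···O binding model for 2-substituted acroleins; if the opposite antipode of 9 results, the mirror-image catalyst is used and nothing else changes.

Step 1
Reactants: 1 3-methylbut-2-enal (prenal)
Product: 3 2-bromo-3-methylbut-2-enal, via dibromoaldehyde 2 (not isolated)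
Conditions: Br2, CH2Cl2, 0 °C; then Et3N, 0 °C → rt
Reagents that add atoms: bromine, BrBr
Why: Bromination–dehydrobromination of an enal: Br2 adds across the trisubstituted C=C and Et3N removes the acidic α-hydrogen of 2 with loss of the tertiary bromide, the standard entry to α-bromo enals, and no stereocentre survives.

Step 2
Reactants: 3 2-bromo-3-methylbut-2-enal
Product: 4 2-bromo-3-methylbut-2-en-1-ol
Conditions: NaBH4, MeOH, 0 °C
Reagents that add atoms: none
Why: Borohydride 1,2-reduction of the aldehyde; the fully substituted, bromine-bearing C=C is a poor conjugate acceptor, so the allylic alcohol should form cleanly.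

Step 3
Reactants: 4 2-bromo-3-methylbut-2-en-1-ol
Product: 6 4-bromo-3,3-dimethylpent-4-enal, via allyl vinyl ether 5 (not isolated)
Conditions: ethyl vinyl ether (solvent), Hg(OAc)2 (5 mol %), reflux; evaporate; xylene, 140 °C, sealed tube
Reagents that add atoms: ethyl vinyl ether, C=COCC
Why: Transvinylation followed by the aliphatic Claisen rearrangement: the [3,3] shift of 5 transposes the allyl unit, so the former Me2C= terminus becomes the quaternary gem-dimethyl carbon (C11) and the bromine-bearing carbon ends as the 2-bromo-1-alkene (C10) in one event.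

Step 4
Reactants: 6 4-bromo-3,3-dimethylpent-4-enal
Product: 7 4-bromo-3,3-dimethyl-2-methylidenepent-4-enal
Conditions: 37 % aq. CH2O, pyrrolidine (10 mol %), propionic acid (10 mol %), i-PrOH, 45 °C
Reagents that add atoms: formaldehyde, C=O
Why: Amine/acid-catalysed Mannich condensation–elimination (organocatalytic α-methylenation of aldehydes); 6 has a single enolisable position and neopentyl-type aldehydes are competent substrates.

Step 5
Reactants: 7 4-bromo-3,3-dimethyl-2-methylidenepent-4-enal; 8 isoprene
Product: 9 (1R)-1-(3-bromo-2-methylbut-3-en-2-yl)-4-methylcyclohex-3-ene-1-carbaldehyde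
Conditions: (R)-3,3-diphenyl-1-(2-methylphenyl)tetrahydropyrrolo[1,2-c][1,3,2]oxazaborole (20 mol %), HN(SO2CF3)2 (18 mol %), CH2Cl2, −78 → −40 °C
Reagents that add atoms: none
Why: Enantioselective Diels–Alder reaction: the protonated oxazaborolidine binds the s-trans enal through B–O coordination and a formyl C–H···O contact, a catalyst phenyl group shields one enal face so that isoprene adds to the other, and the lowered LUMO enforces the "para" orientation (ring methyl 1,4 to the new quaternary carbon), which together fix the (R)-quaternary carbon that becomes spiro C6; additions of isoprene to α-methylene carbonyl compounds flanked by a gem-dimethyl carbon have close precedent.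

Step 6
Reactants: 9 (1R)-1-(3-bromo-2-methylbut-3-en-2-yl)-4-methylcyclohex-3-ene-1-carbaldehyde
Product: 10 (1R)-1-(3-bromo-2-methylbut-3-en-2-yl)-4-methylcyclohex-3-ene-1-carboxylic acid
Conditions: NaClO2, NaH2PO4, 2-methylbut-2-ene (excess), t-BuOH/H2O, 0 °C → rt
Reagents that add atoms: sodium chlorite, [Na+].[O-]Cl=O
Why: Pinnick oxidation: chlorous acid oxidises hindered, non-enolisable aldehydes under buffered conditions and the excess 2-methylbut-2-ene traps the hypochlorous acid before it can attack the ring alkene, so C6 is untouched.

Step 7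
Reactants: 10 (1R)-1-(3-bromo-2-methylbut-3-en-2-yl)-4-methylcyclohex-3-ene-1-carboxylic acid
Product: 11 (1S,4R,6S)-6-bromo-4-(3-bromo-2-methylbut-3-en-2-yl)-1-methyl-2-oxabicyclo[2.2.2]octan-3-one
Conditions: N-bromosuccinimide, CH2Cl2, 0 °C → rt, dark
Reagents that add atoms: N-bromosuccinimide, O=C1CCC(=O)N1Br
Why: Bromolactonisation: only the bromonium ion anti to the carboxyl group can be captured, and closure at the tertiary (Markovnikov) carbon gives the bicyclo[2.2.2] lactone (a tertiary-bromide γ-lactone would form reversibly), so the C3–O bond is necessarily cis and the C2–Br bond trans to the carboxyl carbon, both new stereocentres are dictated by C6, and the electron-poor bromoalkene does not compete.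

Step 8
Reactants: 11 (1S,4R,6S)-6-bromo-4-(3-bromo-2-methylbut-3-en-2-yl)-1-methyl-2-oxabicyclo[2.2.2]octan-3-one
Product: 12 (1S,4R,6S)-6-bromo-4-(3-bromo-2-methylbut-3-en-2-yl)-1-methyl-2-oxabicyclo[2.2.2]octan-3-ol (lactol, both hemiacetal epimers, in equilibrium with the open hydroxy aldehyde)
Conditions: i-Bu2AlH (1.1 equiv), CH2Cl2, −78 °C; aq. KNaC4H4O6
Reagents that add atoms: none
Why: Partial reduction of a lactone to the lactol relies on the low-temperature stability of the aluminium hemiacetal, which the neopentyl-type carbonyl reinforces; the hemiacetal carbon is an inconsequential epimer mixture because it returns to sp2 in step 9.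

Step 9
Reactants: 12 lactol
Product: 14 (1R,3S,4S)-3-bromo-1-(3-bromo-2-methylbut-3-en-2-yl)-4-chloro-4-methylcyclohexane-1-carbaldehyde, via chlorosulfite 13 (not isolated)
Conditions: SOCl2 (1.2 equiv), CH2Cl2, −20 °C; then TiCl4 (10 mol %), −20 → 0 °C
Reagents that add atoms: thionyl chloride, O=S(Cl)Cl
Why: Proposed new method: the lactol is in equilibrium with its tertiary-hydroxy aldehyde, which SOCl2 converts into chlorosulfite 13; TiCl4 triggers ionisation, and the cationic C3 is covered on one face by the vicinal trans bromine (bromine-bridged ion pair), so chloride can only enter on the face the oxygen has just left; the result is net retention (Cl cis to the formyl carbon, trans to Br), and the opening is irreversible because the released formyl group is no nucleophile; the closest known reaction types are the stereoretentive front-side deoxychlorination of cyclic alcohols with SOCl2 and catalytic TiCl4 and retentive substitutions next to bromine through neighbouring-group participation.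

Step 10
Reactants: 14 (1R,3S,4S)-3-bromo-1-(3-bromo-2-methylbut-3-en-2-yl)-4-chloro-4-methylcyclohexane-1-carbaldehyde
Product: 16 2-[(1R,3S,4S)-3-bromo-1-(3-bromo-2-methylbut-3-en-2-yl)-4-chloro-4-methylcyclohexyl]acetaldehyde, via enol ether 15 (not isolated)
Conditions: Ph3P(CH2OMe)Cl, KN(SiMe3)2, THF, 0 °C; add 14, −78 → 0 °C; then 2 M aq. HCl, THF, rt
Reagents that add atoms: (methoxymethyl)triphenylphosphonium chloride, COC[P+](c1ccccc1)(c1ccccc1)c1ccccc1.[Cl-]; water, O
Why: Wittig methoxymethylenation and enol-ether hydrolysis (one-carbon aldehyde homologation); the non-enolisable aldehyde cannot be deprotonated by the ylide, low temperature keeps the alkyl halides out of elimination, and no stereocentre is involved.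

Step 11
Reactants: 16 2-[(1R,3S,4S)-3-bromo-1-(3-bromo-2-methylbut-3-en-2-yl)-4-chloro-4-methylcyclohexyl]acetaldehyde
Product: 17 2-[(1S,3S,4S)-3-bromo-1-(3-bromo-2-methylbut-3-en-2-yl)-4-chloro-4-methylcyclohexyl]prop-2-enal
Conditions: 37 % aq. CH2O, pyrrolidine (10 mol %), propionic acid (10 mol %), i-PrOH, 45 °C
Reagents that add atoms: formaldehyde, C=O
Why: The same organocatalytic Mannich–elimination α-methylenation as in step 4 installs the C7=C14 methylene under nearly neutral conditions that spare the bromochloride and avoid olefination of a very hindered ketone; the descriptor at C6 changes only through priorities.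

Step 12
Reactants: 17 2-[(1S,3S,4S)-3-bromo-1-(3-bromo-2-methylbut-3-en-2-yl)-4-chloro-4-methylcyclohexyl]prop-2-enal
Product: 18 (3R)-2-[(1S,3S,4S)-3-bromo-1-(3-bromo-2-methylbut-3-en-2-yl)-4-chloro-4-methylcyclohexyl]penta-1,4-dien-3-ol
Conditions: Zn(CH=CH2)2 (2 equiv, salt-free stock solution), (+)-3-exo-morpholinoisoborneol (10 mol %), toluene, −20 → 0 °C; H2O
Reagents that add atoms: divinylzinc, C=C[Zn]C=C
Why: Amino-alkoxide-catalysed enantioselective 1,2-addition of an alkenylzinc reagent: ligand-accelerated vinyl transfer to the Re face of the enal through the bimetallic six-membered transition state sets (8R) under reagent control, because the nearest resident stereocentre C6 offers almost no bias (its two ring CH2 arms are alike) and organozinc reagents leave the alkyl halides alone.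

Step 13
Reactants: 18 (3R)-2-[(1S,3S,4S)-3-bromo-1-(3-bromo-2-methylbut-3-en-2-yl)-4-chloro-4-methylcyclohexyl]penta-1,4-dien-3-ol
Product: 19 (2S,3S,6S,8R)-2,10-dibromo-3-chlorochamigra-7(14),9-dien-8-ol (target)
Conditions: RuCl2(=CH-C6H4-2-O-i-Pr)[1,3-bis(2-methylphenyl)imidazolidin-2-ylidene] (10 mol %), 2,6-dichloro-1,4-benzoquinone (20 mol %), toluene (0.002 M), 80 °C, argon sparge
Reagents that add atoms: none
Why: Ring-closing olefin metathesis by the metallacyclobutane mechanism: the catalyst loads on the only monosubstituted alkene, the C9 vinyl group activated by the allylic hydroxyl, and the Ru=C9 alkylidene adds to the bromoalkene with C9 bonding to C10 and Ru to the CH2 terminus, so cycloreversion releases the C9=C10 bromoalkene and Ru=CH2 and no Ru=C(Br) carbene is formed. The closest known reaction types are ring-closing metatheses of 2-chloro- and 2-bromo-1-alkenes to five- to seven-membered cyclic alkenyl halides and closures of trisubstituted alkenes next to quaternary carbons with small-NHC ruthenium catalysts. One ring is closed, six-membered ring B, by diene closure in which both reacting carbons become endocyclic and ethene is lost; this single event creates the spiro[5.5]undecane, places the vinylic bromide and delivers the target without any protecting group. No stereocentre is created, and C2, C3, C6 and C8 are spectators under the neutral conditions. The step needs chemoselectivity among three alkenes and against dimerisation: C7=C14 could only give a three-membered ring with C9 or a four-membered ring with C10. The contiguous fully substituted C6 and C11 compress the two arms (gem-dialkyl effect) while C11 shields the bromoalkene from intermolecular attack by Ru=CH2, and high dilution, ethene removal and the quinone (against Ru–H isomerisation of the bis-allylic alcohol) support this.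

**Compound list**
1 | 3-methylbut-2-enal (prenal) | CC(C)=CC=O | starting material
2 | 2,3-dibromo-3-methylbutanal (not isolated) | CC(C)(Br)C(Br)C=O | intermediate
3 | 2-bromo-3-methylbut-2-enal | CC(C)=C(Br)C=O | intermediate
4 | 2-bromo-3-methylbut-2-en-1-ol | CC(C)=C(Br)CO | intermediate
5 | 2-bromo-1-(ethenyloxy)-3-methylbut-2-ene (not isolated) | C=COCC(Br)=C(C)C | intermediate
6 | 4-bromo-3,3-dimethylpent-4-enal | O=CCC(C)(C)C(Br)=C | intermediate
7 | 4-bromo-3,3-dimethyl-2-methylidenepent-4-enal | O=CC(=C)C(C)(C)C(Br)=C | intermediate
8 | isoprene | C=CC(C)=C | starting material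
9 | (1R)-1-(3-bromo-2-methylbut-3-en-2-yl)-4-methylcyclohex-3-ene-1-carbaldehyde | O=C[C@]1(C(C)(C)C(Br)=C)CCC(C)=CC1 | intermediate
10 | (1R)-1-(3-bromo-2-methylbut-3-en-2-yl)-4-methylcyclohex-3-ene-1-carboxylic acid | OC(=O)[C@]1(C(C)(C)C(Br)=C)CCC(C)=CC1 | intermediate
11 | (1S,4R,6S)-6-bromo-4-(3-bromo-2-methylbut-3-en-2-yl)-1-methyl-2-oxabicyclo[2.2.2]octan-3-one | O=C1O[C@@]2(C)CC[C@]1(C(C)(C)C(Br)=C)C[C@@H]2Br | intermediate
12 | (1S,4R,6S)-6-bromo-4-(3-bromo-2-methylbut-3-en-2-yl)-1-methyl-2-oxabicyclo[2.2.2]octan-3-ol (hemiacetal epimers) | OC1O[C@@]2(C)CC[C@]1(C(C)(C)C(Br)=C)C[C@@H]2Br | intermediate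
13 | tertiary chlorosulfite of the open hydroxy aldehyde form of 12 (not isolated) | O=C[C@]1(C(C)(C)C(Br)=C)CC[C@](C)(OS(Cl)=O)[C@@H](Br)C1 | intermediate
14 | (1R,3S,4S)-3-bromo-1-(3-bromo-2-methylbut-3-en-2-yl)-4-chloro-4-methylcyclohexane-1-carbaldehyde | O=C[C@]1(C(C)(C)C(Br)=C)CC[C@](C)(Cl)[C@@H](Br)C1 | intermediate
15 | methyl enol ether of 16, E/Z mixture (not isolated) | COC=C[C@]1(C(C)(C)C(Br)=C)CC[C@](C)(Cl)[C@@H](Br)C1 | intermediate
16 | 2-[(1R,3S,4S)-3-bromo-1-(3-bromo-2-methylbut-3-en-2-yl)-4-chloro-4-methylcyclohexyl]acetaldehyde | O=CC[C@]1(C(C)(C)C(Br)=C)CC[C@](C)(Cl)[C@@H](Br)C1 | intermediate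
17 | 2-[(1S,3S,4S)-3-bromo-1-(3-bromo-2-methylbut-3-en-2-yl)-4-chloro-4-methylcyclohexyl]prop-2-enal | O=CC(=C)[C@]1(C(C)(C)C(Br)=C)CC[C@](C)(Cl)[C@@H](Br)C1 | intermediate
18 | (3R)-2-[(1S,3S,4S)-3-bromo-1-(3-bromo-2-methylbut-3-en-2-yl)-4-chloro-4-methylcyclohexyl]penta-1,4-dien-3-ol | C=C[C@@H](O)C(=C)[C@]1(C(C)(C)C(Br)=C)CC[C@](C)(Cl)[C@@H](Br)C1 | intermediate
19 | (2S,3S,6S,8R)-2,10-dibromo-3-chlorochamigra-7(14),9-dien-8-ol | C=C1[C@H](O)C=C(Br)C(C)(C)[C@]12CC[C@](C)(Cl)[C@@H](Br)C2 | target

Total step count: 13. Longest linear sequence: 13 steps (1 → 19).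

**Steps most likely to fail**

Step 9 (labelled step). Ionisation at C3 may end in proton loss (elimination), in erosion of configuration, or in migration of bromine. The fallback sets out from 9 and comes back at 14. The ring-A alkene of 9 is bromochlorinated directly with N-bromosuccinimide and ClTi(O-i-Pr)3 in CH2Cl2 at −20 °C, a known intermolecular anti, Markovnikov bromochlorination that bypasses 10–13. It should give 14 together with the (1R,3R,4R)-diastereomeric bromochloride F1. The two are separated by chromatography, and F1 is returned to 9 by reductive elimination with zinc dust in ethanol and resubmitted.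

Step 13. Closure onto the hindered, electron-poor bromoalkene may be so slow that catalyst decay, isomerisation of the bis-allylic alcohol or dimerisation at the vinyl group takes over. The fallback sets out from 18 and comes back at 19; bromine is exchanged for boron before the ring is closed.
- Borylation of the alkenyl bromide of 18 with bis(pinacolato)diboron (PdCl2(PPh3)2, PPh3, KOPh, toluene, 50 °C) gives the pinacol alkenylboronate analogue of 18, F2.
- Alkenyl pinacolboronates are established, non-poisoning partners in ring-closing metathesis and should close under the conditions of step 13 to the cyclic C10 alkenylboronate analogue of 19, F3.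
- The C–B bond of F3 is converted into C–Br with CuBr2 in aqueous methanol.

Step 5. The bulky α-substituent may make the cycloaddition sluggish and blunt the facial discrimination by the catalyst. The fallback sets out from 4 and comes back at 11.
- Alcohol 4 is esterified (dicyclohexylcarbodiimide, 4-dimethylaminopyridine) with commercial 4-methylcyclohex-3-ene-1-carboxylic acid to the allylic ester F4.
- LiN(i-Pr)2 and Me3SiCl at −78 °C give the silyl ketene acetal F5.
- The Ireland–Claisen rearrangement of F5 on warming forms the C6–C11 bond and the bromoalkene at once and gives the trimethylsilyl ester F6, which is hydrolysed on work-up to the racemic acid F7.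
- Bromolactonisation as in step 7 gives the racemic bromolactone F8, which is resolved by preparative chromatography on a chiral stationary phase; the (1S,4R,6S) antipode is 11.

**Further compounds**
F1 | step 9 | (1R,3R,4R)-3-bromo-1-(3-bromo-2-methylbut-3-en-2-yl)-4-chloro-4-methylcyclohexane-1-carbaldehyde | O=C[C@]1(C(C)(C)C(Br)=C)CC[C@@](C)(Cl)[C@H](Br)C1
F2 | step 13 | pinacol alkenylboronate analogue of 18 (boronate in place of the vinylic Br, stereocentres as in 18) | C=C[C@@H](O)C(=C)[C@]1(C(C)(C)C(=C)B2OC(C)(C)C(C)(C)O2)CC[C@](C)(Cl)[C@@H](Br)C1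
F3 | step 13 | cyclic C10 pinacol alkenylboronate analogue of 19 (stereocentres as in 19) | C=C1[C@H](O)C=C(B2OC(C)(C)C(C)(C)O2)C(C)(C)[C@]12CC[C@](C)(Cl)[C@@H](Br)C2
F4 | step 5 | 2-bromo-3-methylbut-2-en-1-yl 4-methylcyclohex-3-ene-1-carboxylate (racemic) | CC1=CCC(CC1)C(=O)OCC(Br)=C(C)C
F5 | step 5 | trimethylsilyl ketene acetal of F4 | CC1=CCC(CC1)=C(O[Si](C)(C)C)OCC(Br)=C(C)C
F6 | step 5 | trimethylsilyl 1-(3-bromo-2-methylbut-3-en-2-yl)-4-methylcyclohex-3-ene-1-carboxylate (racemic) | C[Si](C)(C)OC(=O)C1(C(C)(C)C(Br)=C)CCC(C)=CC1
F7 | step 5 | racemic 10 (both antipodes) | OC(=O)[C@]1(C(C)(C)C(Br)=C)CCC(C)=CC1.OC(=O)[C@@]1(C(C)(C)C(Br)=C)CCC(C)=CC1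
F8 | step 5 | racemic 11 (both antipodes) | O=C1O[C@@]2(C)CC[C@]1(C(C)(C)C(Br)=C)C[C@@H]2Br.O=C1O[C@]2(C)CC[C@@]1(C(C)(C)C(Br)=C)C[C@H]2Br
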